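**Strategy.** Both quaternary stereocentres are bought as natural (S)-bakuchiol; only the carbinol C12' must be created (bakuchiol numbering, primes for the phenol-bearing unit; ring A is the ether-bearing benzene ring). Everything rests on the C11'–C12' bond, and the key step exploits that C12' lies between the fully substituted ether carbon C13' (two methyls, oxygen of ring A) and the unbranched C10'–C11' tether to quaternary C9'. One bakuchiol is capped on oxygen as a 2-aryloxy-2-methylpropanal without α-hydrogen; a second is cut back by four carbons to a primary iodide. The key step turns the iodide into an alkylzinc that adds to the aldehyde under a chiral titanium bis(sulfonamide) catalyst, joining both halves and setting 12'S at once.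

Key step: step 8

Remark: (S)-bakuchiol is assumed to be available commercially as the enantiopure natural product; it supplies both quaternary stereocentres unchanged.

Step 1
Reactants: 1 (S)-bakuchiol; 2 ethyl 2-bromo-2-methylpropanoate
Product: 3 ethyl 2-{4-[(1E,3S)-3-ethenyl-3,7-dimethylocta-1,6-dien-1-yl]phenoxy}-2-methylpropanoate
Conditions: Cs2CO3, DMF, 60 °C
Reagents that add atoms: none
Why: Williamson-type O-alkylation of the caesium phenoxide by the tertiary α-bromo ester (the etherification used for fibrates) should install the hindered C13'–O aryl ether early, with the remote stereocentre untouched.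

Step 2
Reactants: 3 the aryloxy ester
Product: 4 2-{4-[(1E,3S)-3-ethenyl-3,7-dimethylocta-1,6-dien-1-yl]phenoxy}-2-methylpropanal
Conditions: i-Bu2AlH (1.1 equiv), CH2Cl2, −78 °C; then aq. KNaC4H4O6
Reagents that add atoms: none
Why: Partial ester reduction should stop at the aldehyde because the tetrahedral aluminium hemiacetal, chelated by the α-aryloxy oxygen and flanked by a fully substituted carbon, persists at −78 °C until work-up.

Step 3
Reactants: 1 (S)-bakuchiol
Product: 5 tert-butyl{4-[(1E,3S)-3-ethenyl-3,7-dimethylocta-1,6-dien-1-yl]phenoxy}dimethylsilane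
Conditions: TBSCl, imidazole, DMF, 25 °C
Reagents that add atoms: tert-butyldimethylsilyl chloride, CC(C)(C)[Si](C)(C)Cl
Why: Standard phenol silylation masks the acidic O–H for the later organozinc chemistry and gives an aryl silyl ether that tolerates the oxidative and mildly acidic steps that follow.

Step 4
Reactants: 5 the silyl ether of bakuchiol
Product: 6 tert-butyl(4-{(1E,3S)-5-(3,3-dimethyloxiran-2-yl)-3-ethenyl-3-methylpent-1-en-1-yl}phenoxy)dimethylsilane, both epimers at the oxirane CH
Conditions: mCPBA (1.0 equiv), CH2Cl2, −20 to 0 °C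
Reagents that add atoms: 3-chloroperoxybenzoic acid, OOC(=O)c1cccc(Cl)c1
Why: Prilezhaev epoxidation should be fastest at the remote trisubstituted alkene, since the vinyl and styryl alkenes are less substituted and both flanked by the quaternary carbon; the oxirane stereocentre forms without control and is destroyed in step 5.

Step 5
Reactants: 6 the epoxide
Product: 8 (4S,5E)-6-{4-[(tert-butyldimethylsilyl)oxy]phenyl}-4-ethenyl-4-methylhex-5-enal, via glycol 7 (not isolated)
Conditions: H5IO6, THF/Et2O, 0 °C
Reagents that add atoms: none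
Why: Periodic acid should open the epoxide to the glycol and cleave it in the same flask (Malaprade cleavage), excising the three terminal carbons as acetone while the other two alkenes and the aryl silyl ether stay intact.

Step 6
Reactants: 8 the aldehyde
Product: 9 (4S,5E)-6-{4-[(tert-butyldimethylsilyl)oxy]phenyl}-4-ethenyl-4-methylhex-5-enoic acid
Conditions: NaClO2, NaH2PO4, 2-methylbut-2-ene, t-BuOH/H2O, 25 °C
Reagents that add atoms: sodium chlorite, [Na+].[O-]Cl=O
Why: Pinnick oxidation converts the aldehyde into the acid under buffered conditions, the excess 2-methylbut-2-ene scavenging hypochlorous acid so that the alkenes and the electron-rich arene are spared.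

Step 7
Reactants: 9 the acid
Product: 11 tert-butyl{4-[(1E,3S)-3-ethenyl-5-iodo-3-methylpent-1-en-1-yl]phenoxy}dimethylsilane, via Barton ester 10 (not isolated)
Conditions: 1-hydroxypyridine-2(1H)-thione, DCC, DMAP (cat.), CH2Cl2, dark, 0 to 25 °C; then CHI3, visible light, 25 °C
Reagents that add atoms: iodoform, IC(I)I
Why: Barton decarboxylative iodination: light-induced homolysis of the thiohydroxamate ester releases CO2 and the primary radical at the future C11', which should abstract iodine from iodoform much faster than it could close a four-membered ring onto the neighbouring alkenes, and the quaternary stereocentre is not involved.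

Step 8
Reactants: 11 the primary iodide; 4 the aryloxy aldehyde
Product: 14 (3S,6S,7E)-8-{4-[(tert-butyldimethylsilyl)oxy]phenyl}-6-ethenyl-2-{4-[(1E,3S)-3-ethenyl-3,7-dimethylocta-1,6-dien-1-yl]phenoxy}-2,6-dimethyloct-7-en-3-ol, via dialkylzinc 12 (not isolated), via mixed alkylzinc 13 (not isolated)
Conditions: 11 (1.5 equiv), Et2Zn (neat), CuI (0.3 mol %), 50 °C, then volatiles removed in vacuo; (Me3SiCH2)2Zn, Et2O, 25 °C; then Ti(OiPr)4 (2 equiv), (1R,2R)-N,N'-bis(trifluoromethanesulfonyl)cyclohexane-1,2-diamine (8 mol %), 4 (1.0 equiv), toluene, −20 to 0 °C; aq. NH4Cl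
Reagents that add atoms: none
Why: Copper-catalysed iodine–zinc exchange should convert the primary iodide into dialkylzinc 12, which redistributes with (Me3SiCH2)2Zn to the mixed reagent 13 whose Me3SiCH2 group does not transfer; the alkyl group then passes to the chiral titanium bis(sulfonamide) isopropoxide complex and adds to the titanium-bound aldehyde, forming the C11'–C12' bond. The closest known reaction type is the Ti(OiPr)4/bis(trifluoromethanesulfonamide)-catalysed enantioselective addition of functionalised dialkylzinc and alkyl(trimethylsilylmethyl)zinc reagents to aldehydes. No ring is closed. The new C12' stereocentre is under catalyst control: by analogy with benzaldehyde, the (1R,2R)-ligand should deliver the alkyl group to the Si face of 4, in which the CMe2OAr group takes the place of the aryl group, and this corresponds to 12'S; the two quaternary stereocentres are remote and should not bias the addition. The step needs 1,2-addition to win over β-hydride reduction and needs both partners to stay intact: 4 has no α-hydrogen and carries only a hindered, weakly coordinating aryloxy group on C13', so it cannot enolise or self-condense, and the primary alkylzinc is a polar nucleophile for which closure onto the vinyl or styryl group would mean a four-membered ring.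

Step 9
Reactants: 14 the silyl ether of the target
Product: 15 (12'S)-bisbakuchiol C
Conditions: Bu4NF, THF, 0 °C; aq. NH4Cl
Reagents that add atoms: none
Why: Fluoride should cleave the aryl silyl ether through Si–F bond formation under conditions that leave the tertiary alkyl aryl ether, the secondary alcohol and all alkenes unchanged, so no stereocentre is affected.

**Compound list**

1 | (S)-bakuchiol, 4-[(1E,3S)-3-ethenyl-3,7-dimethylocta-1,6-dien-1-yl]phenol | C=C[C@@](C)(/C=C/c1ccc(O)cc1)CCC=C(C)C | starting material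
2 | ethyl 2-bromo-2-methylpropanoate | CCOC(=O)C(C)(C)Br | starting material
3 | ethyl 2-{4-[(1E,3S)-3-ethenyl-3,7-dimethylocta-1,6-dien-1-yl]phenoxy}-2-methylpropanoate | C=C[C@@](C)(/C=C/c1ccc(OC(C)(C)C(=O)OCC)cc1)CCC=C(C)C | intermediate
4 | 2-{4-[(1E,3S)-3-ethenyl-3,7-dimethylocta-1,6-dien-1-yl]phenoxy}-2-methylpropanal | C=C[C@@](C)(/C=C/c1ccc(OC(C)(C)C=O)cc1)CCC=C(C)C | intermediate
5 | tert-butyl{4-[(1E,3S)-3-ethenyl-3,7-dimethylocta-1,6-dien-1-yl]phenoxy}dimethylsilane | C=C[C@@](C)(/C=C/c1ccc(O[Si](C)(C)C(C)(C)C)cc1)CCC=C(C)C | intermediate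
6 | tert-butyl(4-{(1E,3S)-5-(3,3-dimethyloxiran-2-yl)-3-ethenyl-3-methylpent-1-en-1-yl}phenoxy)dimethylsilane, both epimers at the oxirane CH | C=C[C@@](C)(/C=C/c1ccc(O[Si](C)(C)C(C)(C)C)cc1)CCC1OC1(C)C | intermediate
7 | (6S,7E)-8-{4-[(tert-butyldimethylsilyl)oxy]phenyl}-6-ethenyl-2,6-dimethyloct-7-ene-2,3-diol, both epimers at C3 (glycol, not isolated) | C=C[C@@](C)(/C=C/c1ccc(O[Si](C)(C)C(C)(C)C)cc1)CCC(O)C(C)(C)O | intermediate
8 | (4S,5E)-6-{4-[(tert-butyldimethylsilyl)oxy]phenyl}-4-ethenyl-4-methylhex-5-enal | C=C[C@@](C)(/C=C/c1ccc(O[Si](C)(C)C(C)(C)C)cc1)CCC=O | intermediate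
9 | (4S,5E)-6-{4-[(tert-butyldimethylsilyl)oxy]phenyl}-4-ethenyl-4-methylhex-5-enoic acid | C=C[C@@](C)(/C=C/c1ccc(O[Si](C)(C)C(C)(C)C)cc1)CCC(=O)O | intermediate
10 | 2-thioxopyridin-1(2H)-yl (4S,5E)-6-{4-[(tert-butyldimethylsilyl)oxy]phenyl}-4-ethenyl-4-methylhex-5-enoate (Barton ester, not isolated) | C=C[C@@](C)(/C=C/c1ccc(O[Si](C)(C)C(C)(C)C)cc1)CCC(=O)On1ccccc1=S | intermediate
11 | tert-butyl{4-[(1E,3S)-3-ethenyl-5-iodo-3-methylpent-1-en-1-yl]phenoxy}dimethylsilane | C=C[C@@](C)(/C=C/c1ccc(O[Si](C)(C)C(C)(C)C)cc1)CCI | intermediate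
12 | bis{(3S,4E)-5-[4-(tert-butyldimethylsilyloxy)phenyl]-3-ethenyl-3-methylpent-4-en-1-yl}zinc (not isolated) | C=C[C@@](C)(/C=C/c1ccc(O[Si](C)(C)C(C)(C)C)cc1)CC[Zn]CC[C@@](C)(C=C)/C=C/c1ccc(O[Si](C)(C)C(C)(C)C)cc1 | intermediate
13 | {(3S,4E)-5-[4-(tert-butyldimethylsilyloxy)phenyl]-3-ethenyl-3-methylpent-4-en-1-yl}[(trimethylsilyl)methyl]zinc (not isolated) | C[Si](C)(C)C[Zn]CC[C@@](C)(C=C)/C=C/c1ccc(O[Si](C)(C)C(C)(C)C)cc1 | intermediate
14 | (3S,6S,7E)-8-{4-[(tert-butyldimethylsilyl)oxy]phenyl}-6-ethenyl-2-{4-[(1E,3S)-3-ethenyl-3,7-dimethylocta-1,6-dien-1-yl]phenoxy}-2,6-dimethyloct-7-en-3-ol (silyl ether of the target at its phenol) | C=C[C@@](C)(/C=C/c1ccc(OC(C)(C)[C@@H](O)CC[C@@](C)(C=C)/C=C/c2ccc(O[Si](C)(C)C(C)(C)C)cc2)cc1)CCC=C(C)C | intermediate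
15 | (12'S)-bisbakuchiol C, (3S,6S,7E)-6-ethenyl-2-{4-[(1E,3S)-3-ethenyl-3,7-dimethylocta-1,6-dien-1-yl]phenoxy}-8-(4-hydroxyphenyl)-2,6-dimethyloct-7-en-3-ol | C=C[C@@](C)(/C=C/c1ccc(OC(C)(C)[C@@H](O)CC[C@@](C)(C=C)/C=C/c2ccc(O)cc2)cc1)CCC=C(C)C | target

**Step count and risks**

Total steps: 9. Longest linear sequence: 7 steps (steps 3 to 9).

Steps most likely to fail:

1. Step 8. Alkyl transfer to the neopentyl-type aldehyde may be slow, β-hydride reduction of the aldehyde by the zinc reagent may compete, or facial selectivity may be eroded. The fallback sets out from 11 and 4 and comes back at 14. Iodide 11 would undergo iodine–lithium exchange (t-BuLi, pentane/Et2O, −78 °C) to the alkyllithium F1, which should add to 4 at −78 °C without facial control to give the C12' epimer mixture F2. Dess–Martin oxidation (CH2Cl2, NaHCO3) should give the ketone F3. Corey–Bakshi–Shibata reduction with catecholborane and (R)-2-methyl-CBS-oxazaborolidine (toluene, −78 °C), with CMe2OAr as the large group, should then return 14 with the 12'S configuration.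

2. Step 7. The primary radical may be intercepted by the thiocarbonyl group of the ester before iodine transfer, or chain-carrying radicals may add to the alkenes. The fallback sets out from 8 and comes back at 11 without any carbon radical. Aldehyde 8 would be condensed with morpholine (K2CO3, toluene, 25 °C) to the enamine F4. Aerobic copper-catalysed cleavage of the enamine double bond (CuCl cat., O2, MeCN, 25 °C) should give the one-carbon-shorter aldehyde F5. Reduction with NaBH4 (MeOH, 0 °C) gives the primary alcohol F6, and Appel iodination (I2, PPh3, imidazole, CH2Cl2, 0 °C) would return 11.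

3. Step 4. Epoxidation may also occur at the electron-rich styryl alkene, or over-oxidation may set in. The fallback sets out from 5 and comes back at 8. Upjohn dihydroxylation of 5 (OsO4 cat., N-methylmorpholine N-oxide, acetone/H2O, 0 °C) should single out the remote trisubstituted alkene, since osmylation responds strongly to the steric shielding that the quaternary carbon exerts on the vinyl and styryl alkenes. It would give glycol 7 directly, which would be isolated and cleaved with NaIO4 (THF/H2O, 25 °C) to 8.

**Further compounds**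

F1 | step 8 | {(3S,4E)-5-[4-(tert-butyldimethylsilyloxy)phenyl]-3-ethenyl-3-methylpent-4-en-1-yl}lithium | [Li]CC[C@@](C)(C=C)/C=C/c1ccc(O[Si](C)(C)C(C)(C)C)cc1
F2 | step 8 | (6S,7E)-8-{4-[(tert-butyldimethylsilyl)oxy]phenyl}-6-ethenyl-2-{4-[(1E,3S)-3-ethenyl-3,7-dimethylocta-1,6-dien-1-yl]phenoxy}-2,6-dimethyloct-7-en-3-ol, both epimers at C3 | C=C[C@@](C)(/C=C/c1ccc(OC(C)(C)C(O)CC[C@@](C)(C=C)/C=C/c2ccc(O[Si](C)(C)C(C)(C)C)cc2)cc1)CCC=C(C)C
F3 | step 8 | (6S,7E)-8-{4-[(tert-butyldimethylsilyl)oxy]phenyl}-6-ethenyl-2-{4-[(1E,3S)-3-ethenyl-3,7-dimethylocta-1,6-dien-1-yl]phenoxy}-2,6-dimethyloct-7-en-3-one | C=C[C@@](C)(/C=C/c1ccc(OC(C)(C)C(=O)CC[C@@](C)(C=C)/C=C/c2ccc(O[Si](C)(C)C(C)(C)C)cc2)cc1)CCC=C(C)C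
F4 | step 7 | 4-[(1E,4S,5E)-6-{4-[(tert-butyldimethylsilyl)oxy]phenyl}-4-ethenyl-4-methylhexa-1,5-dien-1-yl]morpholine | C=C[C@@](C)(/C=C/c1ccc(O[Si](C)(C)C(C)(C)C)cc1)C/C=C/N1CCOCC1
F5 | step 7 | (3S,4E)-5-{4-[(tert-butyldimethylsilyl)oxy]phenyl}-3-ethenyl-3-methylpent-4-enal | C=C[C@@](C)(/C=C/c1ccc(O[Si](C)(C)C(C)(C)C)cc1)CC=O
F6 | step 7 | (3S,4E)-5-{4-[(tert-butyldimethylsilyl)oxy]phenyl}-3-ethenyl-3-methylpent-4-en-1-ol | C=C[C@@](C)(/C=C/c1ccc(O[Si](C)(C)C(C)(C)C)cc1)CCO
F0 | step 4 | none | none
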